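Everything rests on closing the furan ring (O1′, C2′–C5′; C3′ carries C18) last, through its C3′=C4′ ring alkene. In one operation, ring-closing metathesis of an allyl 1-ethoxyallyl acetal and acid-induced loss of ethanol turn an open-chain terminus into the 3-alkylfuran, so the ring least tolerant of acid and oxidants never meets the aluminium, copper, strong-base and alkylating steps. The precursor is the (5E)-4-O-methyl tetronate (lactone O1, C2–C5) bearing the whole C6–C18 chain, with the C7 stereocentre and the skipped C11=C12/C14=C15 diene in place, ending in C18H2–C(=CH2)–CH2–O–CH(OEt)–CH=CH2. The hindered (5E) enol-lactone alkene is set earlier by a stereoretentive acyclic sequence.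

Key step: step 17

Remark: the acetal carbon of 28 arises as both epimers, which is immaterial because it becomes the sp2 carbon C5′; phosphonate 20 is taken as purchasable (otherwise one bromination of the Still–Gennari phosphonate).

Step 1
Reactants: 1 (4-bromobut-1-yn-1-yl)trimethylsilane
Product: 2 [4-(trimethylsilyl)but-3-yn-1-yl]magnesium bromide (titrated THF stock solution, divided between steps 2 and 6)
Conditions: Mg turnings (I2 crystal), THF, 35 °C; solution titrated and kept under Ar at 0 °C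
Reagents that add atoms: magnesium, [Mg]
Why: Grignard formation by insertion of magnesium into the primary C–Br bond; the silyl cap removes the acidic alkyne hydrogen, so the homopropargylic reagent should be stable in THF and one batch can serve both couplings.

Step 2
Reactants: 2 [4-(trimethylsilyl)but-3-yn-1-yl]magnesium bromide; 3 3-chloro-2-(chloromethyl)prop-1-ene
Product: 4 [6-(chloromethyl)hept-6-en-1-yn-1-yl]trimethylsilane
Conditions: 3 (4 equiv), CuI (5 mol%), THF, −30 to 0 °C, slow addition of 2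
Reagents that add atoms: none
Why: Copper-catalysed Grignard allylation replaces one chloride of the symmetrical dichloride (SN2 and SN2′ paths give the same product), and the excess of 3 with inverse addition should hold the reaction at mono-substitution.

Step 3
Reactants: 4 [6-(chloromethyl)hept-6-en-1-yn-1-yl]trimethylsilane
Product: 6 2-methylidenehept-6-yn-1-ol, via acetate 5 (not isolated)
Conditions: KOAc, DMF, 60 °C; then MeOH, K2CO3, rt
Reagents that add atoms: potassium acetate, CC(=O)[O-].[K+]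
Why: SN2 displacement of the primary allylic chloride by acetate followed by basic methanolysis in the same flask should remove both the acetyl group and the alkynyl trimethylsilyl group.

Step 4
Reactants: 6 2-methylidenehept-6-yn-1-ol
Product: 7 tert-butyl[(2-methylidenehept-6-yn-1-yl)oxy]diphenylsilane
Conditions: t-BuPh2SiCl, imidazole, CH2Cl2, rt
Reagents that add atoms: tert-butyl(chloro)diphenylsilane, CC(C)(C)[Si](Cl)(c1ccccc1)c1ccccc1
Why: Silylation of the primary allylic alcohol gives an ether that tolerates Me3Al, bases and mild acid and can later be removed with fluoride.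

Step 5
Reactants: 8 (R)-3-bromo-2-methylpropan-1-ol
Product: 9 (R)-(3-bromo-2-methylpropoxy)(tert-butyl)dimethylsilane
Conditions: t-BuMe2SiCl, imidazole, CH2Cl2, rt
Reagents that add atoms: tert-butyl(chloro)dimethylsilane, CC(C)(C)[Si](C)(C)Cl
Why: Silylation protects the future C6 oxygen; the stereocentre (future C7) comes from the purchased bromo alcohol and is not touched.

Step 6
Reactants: 9 (R)-(3-bromo-2-methylpropoxy)(tert-butyl)dimethylsilane; 2 [4-(trimethylsilyl)but-3-yn-1-yl]magnesium bromide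
Product: 11 (S)-tert-butyldimethyl[(2-methylhept-6-yn-1-yl)oxy]silane, via silylalkyne 10 (not isolated)
Conditions: 2 (1.5 equiv), Li2CuCl4 (3 mol%), NMP, THF, 0 °C to rt; then MeOH, K2CO3, rt
Reagents that add atoms: none
Why: Copper-catalysed alkyl–alkyl Grignard cross-coupling at the primary bromide joins C8 to C9 without involving the adjacent stereocentre, and methanolic K2CO3 then frees the terminal alkyne while the silyl ether stays.

Step 7
Reactants: 11 (S)-tert-butyldimethyl[(2-methylhept-6-yn-1-yl)oxy]silane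
Product: 13 (2E,7S)-8-[(tert-butyldimethylsilyl)oxy]-3,7-dimethyloct-2-en-1-ol, via alkenylalane 12 (not isolated)
Conditions: Me3Al (2.5 equiv), Cp2ZrCl2 (0.25 equiv), CH2Cl2, 0 °C to rt; volatiles removed; n-BuLi, THF–hexane, −78 °C; (CH2O)n, −78 °C to rt
Reagents that add atoms: trimethylaluminium, C[Al](C)C; formaldehyde (as paraformaldehyde), C=O
Why: Negishi carboalumination adds methyl and aluminium syn across the alkyne with methyl on the internal carbon, and hydroxymethylation of the derived alanate with retention should fix the (E)-C11=C12 alkene.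

Step 8
Reactants: 13 (2E,7S)-8-[(tert-butyldimethylsilyl)oxy]-3,7-dimethyloct-2-en-1-ol
Product: 15 tert-butyl{[(2S,6E)-8-chloro-2,6-dimethyloct-6-en-1-yl]oxy}dimethylsilane, via allylic mesylate 14 (not isolated)
Conditions: MsCl, 2,4,6-collidine, LiCl, DMF, 0 °C
Reagents that add atoms: methanesulfonyl chloride, CS(=O)(=O)Cl (kept only in 14); lithium chloride, [Li+].[Cl-]
Why: Mesylation and in situ SN2 displacement by chloride should give the primary allylic chloride without allylic transposition or loss of alkene geometry.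

Step 9
Reactants: 7 tert-butyl[(2-methylidenehept-6-yn-1-yl)oxy]diphenylsilane; 15 tert-butyl{[(2S,6E)-8-chloro-2,6-dimethyloct-6-en-1-yl]oxy}dimethylsilane
Product: 17 tert-butyl{[(2S,6E,9E)-15-{[tert-butyl(diphenyl)silyl]oxy}-2,6,10-trimethyl-14-methylidenepentadeca-6,9-dien-1-yl]oxy}dimethylsilane, via alkenylalane 16 (not isolated)
Conditions: 7, Me3Al (2 equiv), Cp2ZrCl2 (0.25 equiv), ClCH2CH2Cl, rt; then 15, Pd(PPh3)4 (5 mol%), THF, rt
Reagents that add atoms: trimethylaluminium, C[Al](C)C
Why: Negishi carboalumination sets the (E)-C14=C15 alkene by syn addition (the 1,1-disubstituted alkene is inert), and zerovalent-palladium-catalysed cross-coupling of the alkenylalane with the allylic chloride forms C13–C14 at the primary terminus with retention of both geometries, giving the skipped diene.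

Step 10
Reactants: 17 tert-butyl{[(2S,6E,9E)-15-{[tert-butyl(diphenyl)silyl]oxy}-2,6,10-trimethyl-14-methylidenepentadeca-6,9-dien-1-yl]oxy}dimethylsilane
Product: 18 (2S,6E,9E)-15-{[tert-butyl(diphenyl)silyl]oxy}-2,6,10-trimethyl-14-methylidenepentadeca-6,9-dien-1-ol
Conditions: camphorsulfonic acid (0.1 equiv), MeOH–CH2Cl2 1:1, 0 °C
Reagents that add atoms: none
Why: Acid-catalysed methanolysis cleaves the primary tert-butyldimethylsilyl ether much faster than the tert-butyldiphenylsilyl ether, and the trisubstituted alkenes should tolerate these mild conditions.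

Step 11
Reactants: 18 (2S,6E,9E)-15-{[tert-butyl(diphenyl)silyl]oxy}-2,6,10-trimethyl-14-methylidenepentadeca-6,9-dien-1-ol
Product: 19 (2S,6E,9E)-15-{[tert-butyl(diphenyl)silyl]oxy}-2,6,10-trimethyl-14-methylidenepentadeca-6,9-dienal
Conditions: Dess–Martin periodinane, NaHCO3, CH2Cl2, 0 °C to rt; used crude at once
Reagents that add atoms: none
Why: Dess–Martin oxidation under buffered, non-basic conditions gives the α-branched aldehyde without epimerising C7 and without touching the alkenes.

Step 12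
Reactants: 19 (2S,6E,9E)-15-{[tert-butyl(diphenyl)silyl]oxy}-2,6,10-trimethyl-14-methylidenepentadeca-6,9-dienal; 20 methyl 2-[bis(2,2,2-trifluoroethoxy)phosphoryl]-2-bromoacetate
Product: 21 methyl (2E,4S,8E,11E)-2-bromo-17-{[tert-butyl(diphenyl)silyl]oxy}-4,8,12-trimethyl-16-methylideneheptadeca-2,8,11-trienoate
Conditions: 20, KOt-Bu, 18-crown-6, THF, −78 °C; then 19, −78 °C
Reagents that add atoms: none
Why: Still–Gennari-type Horner–Wadsworth–Emmons olefination is kinetically controlled and places the aldehyde substituent cis to the ester, so bromine ends up trans to C7 in the (E)-α-bromoacrylate, and the cold, weakly basic phosphonate anion should not epimerise C7.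

Step 13
Reactants: 21 methyl (2E,4S,8E,11E)-2-bromo-17-{[tert-butyl(diphenyl)silyl]oxy}-4,8,12-trimethyl-16-methylideneheptadeca-2,8,11-trienoate; 22 propanoic acid
Product: 23 methyl (2E,4S,8E,11E)-17-{[tert-butyl(diphenyl)silyl]oxy}-4,8,12-trimethyl-16-methylidene-2-(propanoyloxy)heptadeca-2,8,11-trienoate
Conditions: 22 (2 equiv), CuI (10 mol%), 3,4,7,8-tetramethyl-1,10-phenanthroline (20 mol%), Cs2CO3, toluene, 80 °C, Ar
Reagents that add atoms: none
Why: Ullmann-type copper-catalysed O-vinylation of the carboxylate (oxidative addition of the alkenyl C–Br bond to a monovalent copper carboxylate, then C–O reductive elimination) replaces bromine by propanoate with retention of alkene geometry, so the future O1 lies trans to C7.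

Step 14
Reactants: 23 methyl (2E,4S,8E,11E)-17-{[tert-butyl(diphenyl)silyl]oxy}-4,8,12-trimethyl-16-methylidene-2-(propanoyloxy)heptadeca-2,8,11-trienoate
Product: 25 (5E)-5-[(2S,6E,9E)-15-{[tert-butyl(diphenyl)silyl]oxy}-2,6,10-trimethyl-14-methylidenepentadeca-6,9-dien-1-ylidene]-4-methoxy-3-methylfuran-2(5H)-one, via lithium tetronate 24 (not isolated)
Conditions: LiN(SiMe3)2 (2.2 equiv), THF, −78 to 0 °C; then DMPU, Me2SO4 (5 equiv), 0 °C to rt; aq. NH3 quench
Reagents that add atoms: lithium bis(trimethylsilyl)amide, [Li+].C[Si](C)(C)[N-][Si](C)(C)C (lithium kept only in 24); dimethyl sulfate, COS(=O)(=O)OC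
Why: Dieckmann condensation of the propanoate enolate onto the neighbouring methyl ester forms the C3–C4 bond and closes the lactone without disturbing the C5=C6 geometry, and the tetronate anion is then O-methylated at the C4 oxygen by the hard electrophile to give the conjugated 4-methoxybutenolide.

Step 15
Reactants: 25 (5E)-5-[(2S,6E,9E)-15-{[tert-butyl(diphenyl)silyl]oxy}-2,6,10-trimethyl-14-methylidenepentadeca-6,9-dien-1-ylidene]-4-methoxy-3-methylfuran-2(5H)-one
Product: 26 (5E)-5-[(2S,6E,9E)-15-hydroxy-2,6,10-trimethyl-14-methylidenepentadeca-6,9-dien-1-ylidene]-4-methoxy-3-methylfuran-2(5H)-one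
Conditions: Bu4NF, AcOH (1:1), THF, 0 °C to rt
Reagents that add atoms: none
Why: Fluoride-induced desilylation, buffered with acetic acid, frees the allylic alcohol while the vinylogous ester and the (5E) alkene should remain unchanged.

Step 16
Reactants: 26 (5E)-5-[(2S,6E,9E)-15-hydroxy-2,6,10-trimethyl-14-methylidenepentadeca-6,9-dien-1-ylidene]-4-methoxy-3-methylfuran-2(5H)-one; 27 acrolein diethyl acetal (3,3-diethoxyprop-1-ene)
Product: 28 (5E)-5-[(2S,6E,9E)-15-[(1-ethoxyprop-2-en-1-yl)oxy]-2,6,10-trimethyl-14-methylidenepentadeca-6,9-dien-1-ylidene]-4-methoxy-3-methylfuran-2(5H)-one (both acetal epimers)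
Conditions: 27 (10 equiv), pyridinium 4-toluenesulfonate (5 mol%), toluene, 40 °C, reduced pressure; Et3N quench
Reagents that add atoms: none
Why: Acid-catalysed transacetalisation exchanges one ethoxy group of 27 for the primary allylic alcohol and is driven by removal of ethanol.

Step 17
Reactants: 28 (5E)-5-[(2S,6E,9E)-15-[(1-ethoxyprop-2-en-1-yl)oxy]-2,6,10-trimethyl-14-methylidenepentadeca-6,9-dien-1-ylidene]-4-methoxy-3-methylfuran-2(5H)-one
Product: 30 (5E)-5-[(2S,6E,9E)-13-(furan-3-yl)-2,6,10-trimethyltrideca-6,9-dien-1-ylidene]-4-methoxy-3-methylfuran-2(5H)-one, via ethoxydihydrofuran 29 (not isolated)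
Conditions: second-generation Grubbs catalyst [(H2IMes)(PCy3)Cl2Ru=CHPh] (5 mol%), 1,4-benzoquinone (10 mol%), CH2Cl2 (5 mM), 40 °C; then pyridinium 4-toluenesulfonate (20 mol%), rt, same flask
Reagents that add atoms: none
Why: The ruthenium benzylidene first exchanges with the unhindered vinyl group of the acetal, the resulting alkylidene undergoes [2+2] cycloaddition with the C3′=CH2 alkene three atoms away, and cycloreversion of the ruthenacyclobutane releases ethene and leaves C3′=C4′ inside the 2-ethoxy-2,5-dihydrofuran 29; the pyridinium salt then ionises the ring acetal to a cyclic oxocarbenium ion, which sheds a C2′ proton to give the aromatic furan. This is the established diene metathesis of mixed allyl/1-alkoxyallyl acetals to alkoxydihydrofurans, combined with acid-driven loss of alcohol, applied here to a longer substrate. The only ring formed is the five-membered furan ring, closed by ring-closing metathesis between C3′ and C4′, whereas the aromatisation is an elimination and closes nothing. No stereocentre is created, since the acetal carbon of either epimer ends as the sp2 carbon C5′ and C7 and the chain alkenes take no part. Site selectivity among six alkenes is required and should follow from the catalyst loading onto the one monosubstituted alkene and then closing a five-membered ring onto the 1,1-disubstituted neighbour far faster than it can engage the trisubstituted C11=C12 and C14=C15 alkenes or the hindered, conjugated C5=C6 alkene. High dilution and 1,4-benzoquinone are included to suppress dimerisation and ruthenium-hydride isomerisation of the skipped diene.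

Step 18
Reactants: 30 (5E)-5-[(2S,6E,9E)-13-(furan-3-yl)-2,6,10-trimethyltrideca-6,9-dien-1-ylidene]-4-methoxy-3-methylfuran-2(5H)-one
Product: 31 (5E)-5-[(2S,6E,9E)-13-(furan-3-yl)-2,6,10-trimethyltrideca-6,9-dien-1-ylidene]-4-hydroxy-3-methylfuran-2(5H)-one (CNP0017566.1)
Conditions: LiCl (10 equiv), DMSO, 60 °C, Ar, dark; then cold dilute aq. HCl to pH 3
Reagents that add atoms: none
Why: Chloride demethylates the vinylogous carbonate by SN2 attack at the O-methyl carbon (the tetronate anion is a good leaving group) under neutral, non-oxidising conditions that should leave the furan, the skipped diene, the (5E) alkene and C7 unchanged.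

Compound list
1 | (4-bromobut-1-yn-1-yl)trimethylsilane | C[Si](C)(C)C#CCCBr | starting material
2 | [4-(trimethylsilyl)but-3-yn-1-yl]magnesium bromide (titrated THF solution) | C[Si](C)(C)C#CCC[Mg]Br | intermediate
3 | 3-chloro-2-(chloromethyl)prop-1-ene | ClCC(=C)CCl | starting material
4 | [6-(chloromethyl)hept-6-en-1-yn-1-yl]trimethylsilane | C[Si](C)(C)C#CCCCC(=C)CCl | intermediate
5 | 2-methylidene-7-(trimethylsilyl)hept-6-yn-1-yl acetate | CC(=O)OCC(=C)CCCC#C[Si](C)(C)C | intermediate
6 | 2-methylidenehept-6-yn-1-ol | OCC(=C)CCCC#C | intermediate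
7 | tert-butyl[(2-methylidenehept-6-yn-1-yl)oxy]diphenylsilane | CC(C)(C)[Si](OCC(=C)CCCC#C)(c1ccccc1)c1ccccc1 | intermediate
8 | (R)-3-bromo-2-methylpropan-1-ol | OC[C@@H](C)CBr | starting material
9 | (R)-(3-bromo-2-methylpropoxy)(tert-butyl)dimethylsilane | CC(C)(C)[Si](C)(C)OC[C@@H](C)CBr | intermediate
10 | (S)-tert-butyldimethyl{[2-methyl-7-(trimethylsilyl)hept-6-yn-1-yl]oxy}silane | CC(C)(C)[Si](C)(C)OC[C@@H](C)CCCC#C[Si](C)(C)C | intermediate
11 | (S)-tert-butyldimethyl[(2-methylhept-6-yn-1-yl)oxy]silane | CC(C)(C)[Si](C)(C)OC[C@@H](C)CCCC#C | intermediate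
12 | {(1E,7S)-8-[(tert-butyldimethylsilyl)oxy]-2,7-dimethyloct-1-en-1-yl}dimethylalane | CC(C)(C)[Si](C)(C)OC[C@@H](C)CCC/C(C)=C/[Al](C)C | intermediate
13 | (2E,7S)-8-[(tert-butyldimethylsilyl)oxy]-3,7-dimethyloct-2-en-1-ol | CC(C)(C)[Si](C)(C)OC[C@@H](C)CCC/C(C)=C/CO | intermediate
14 | (2E,7S)-8-[(tert-butyldimethylsilyl)oxy]-3,7-dimethyloct-2-en-1-yl methanesulfonate | CC(C)(C)[Si](C)(C)OC[C@@H](C)CCC/C(C)=C/COS(C)(=O)=O | intermediate
15 | tert-butyl{[(2S,6E)-8-chloro-2,6-dimethyloct-6-en-1-yl]oxy}dimethylsilane | CC(C)(C)[Si](C)(C)OC[C@@H](C)CCC/C(C)=C/CCl | intermediate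
16 | [(1E)-6-({[tert-butyl(diphenyl)silyl]oxy}methyl)-2-methylhepta-1,6-dien-1-yl]dimethylalane | C[Al](C)/C=C(\C)CCCC(=C)CO[Si](c1ccccc1)(c1ccccc1)C(C)(C)C | intermediate
17 | tert-butyl{[(2S,6E,9E)-15-{[tert-butyl(diphenyl)silyl]oxy}-2,6,10-trimethyl-14-methylidenepentadeca-6,9-dien-1-yl]oxy}dimethylsilane | CC(C)(C)[Si](C)(C)OC[C@@H](C)CCC/C(C)=C/C/C=C(\C)CCCC(=C)CO[Si](c1ccccc1)(c1ccccc1)C(C)(C)C | intermediate
18 | (2S,6E,9E)-15-{[tert-butyl(diphenyl)silyl]oxy}-2,6,10-trimethyl-14-methylidenepentadeca-6,9-dien-1-ol | OC[C@@H](C)CCC/C(C)=C/C/C=C(\C)CCCC(=C)CO[Si](c1ccccc1)(c1ccccc1)C(C)(C)C | intermediate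
19 | (2S,6E,9E)-15-{[tert-butyl(diphenyl)silyl]oxy}-2,6,10-trimethyl-14-methylidenepentadeca-6,9-dienal | O=C[C@@H](C)CCC/C(C)=C/C/C=C(\C)CCCC(=C)CO[Si](c1ccccc1)(c1ccccc1)C(C)(C)C | intermediate
20 | methyl 2-[bis(2,2,2-trifluoroethoxy)phosphoryl]-2-bromoacetate | COC(=O)C(Br)P(=O)(OCC(F)(F)F)OCC(F)(F)F | starting material
21 | methyl (2E,4S,8E,11E)-2-bromo-17-{[tert-butyl(diphenyl)silyl]oxy}-4,8,12-trimethyl-16-methylideneheptadeca-2,8,11-trienoate | COC(=O)/C(Br)=C\[C@@H](C)CCC/C(C)=C/C/C=C(\C)CCCC(=C)CO[Si](c1ccccc1)(c1ccccc1)C(C)(C)C | intermediate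
22 | propanoic acid | CCC(=O)O | starting material
23 | methyl (2E,4S,8E,11E)-17-{[tert-butyl(diphenyl)silyl]oxy}-4,8,12-trimethyl-16-methylidene-2-(propanoyloxy)heptadeca-2,8,11-trienoate | COC(=O)/C(OC(=O)CC)=C\[C@@H](C)CCC/C(C)=C/C/C=C(\C)CCCC(=C)CO[Si](c1ccccc1)(c1ccccc1)C(C)(C)C | intermediate
24 | lithium 4-olate (lithium tetronate) of (5E)-5-[(2S,6E,9E)-15-{[tert-butyl(diphenyl)silyl]oxy}-2,6,10-trimethyl-14-methylidenepentadeca-6,9-dien-1-ylidene]-4-hydroxy-3-methylfuran-2(5H)-one | [Li+].CC1=C([O-])/C(=C\[C@@H](C)CCC/C(C)=C/C/C=C(\C)CCCC(=C)CO[Si](c2ccccc2)(c2ccccc2)C(C)(C)C)OC1=O | intermediate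
25 | (5E)-5-[(2S,6E,9E)-15-{[tert-butyl(diphenyl)silyl]oxy}-2,6,10-trimethyl-14-methylidenepentadeca-6,9-dien-1-ylidene]-4-methoxy-3-methylfuran-2(5H)-one | CC1=C(OC)/C(=C\[C@@H](C)CCC/C(C)=C/C/C=C(\C)CCCC(=C)CO[Si](c2ccccc2)(c2ccccc2)C(C)(C)C)OC1=O | intermediate
26 | (5E)-5-[(2S,6E,9E)-15-hydroxy-2,6,10-trimethyl-14-methylidenepentadeca-6,9-dien-1-ylidene]-4-methoxy-3-methylfuran-2(5H)-one | CC1=C(OC)/C(=C\[C@@H](C)CCC/C(C)=C/C/C=C(\C)CCCC(=C)CO)OC1=O | intermediate
27 | acrolein diethyl acetal (3,3-diethoxyprop-1-ene) | C=CC(OCC)OCC | starting material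
28 | (5E)-5-[(2S,6E,9E)-15-[(1-ethoxyprop-2-en-1-yl)oxy]-2,6,10-trimethyl-14-methylidenepentadeca-6,9-dien-1-ylidene]-4-methoxy-3-methylfuran-2(5H)-one (both acetal epimers) | CC1=C(OC)/C(=C\[C@@H](C)CCC/C(C)=C/C/C=C(\C)CCCC(=C)COC(OCC)C=C)OC1=O | intermediate
29 | (5E)-5-[(2S,6E,9E)-13-(5-ethoxy-2,5-dihydrofuran-3-yl)-2,6,10-trimethyltrideca-6,9-dien-1-ylidene]-4-methoxy-3-methylfuran-2(5H)-one | CC1=C(OC)/C(=C\[C@@H](C)CCC/C(C)=C/C/C=C(\C)CCCC2=CC(OCC)OC2)OC1=O | intermediate
30 | (5E)-5-[(2S,6E,9E)-13-(furan-3-yl)-2,6,10-trimethyltrideca-6,9-dien-1-ylidene]-4-methoxy-3-methylfuran-2(5H)-one | CC1=C(OC)/C(=C\[C@@H](C)CCC/C(C)=C/C/C=C(\C)CCCc2ccoc2)OC1=O | intermediate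
31 | (5E)-5-[(2S,6E,9E)-13-(furan-3-yl)-2,6,10-trimethyltrideca-6,9-dien-1-ylidene]-4-hydroxy-3-methylfuran-2(5H)-one | CC1=C(O)/C(=C\[C@@H](C)CCC/C(C)=C/C/C=C(\C)CCCc2ccoc2)OC1=O | target

Total step count: 18. Longest linear sequence: 14 steps (steps 5–18, from 8 to 31; the arm from 1 through steps 1–4 and 9–18 is equally long).

Steps most likely to fail

Step 13. The process at risk is slow oxidative addition and C–O reductive elimination at the hindered, electron-poor alkenyl bromide, with protodebromination or erosion of alkene geometry through reversible conjugate addition of carboxylate. The fallback sets out from 21 and comes back at 25; it brings in the ring oxygen intramolecularly. Reduction of 21 with i-Bu2AlH gives the bromoallylic alcohol (2E,4S,8E,11E)-2-bromo-17-{[tert-butyl(diphenyl)silyl]oxy}-4,8,12-trimethyl-16-methylideneheptadeca-2,8,11-trien-1-ol F1, and MnO2 oxidation gives the corresponding bromoenal F2. Aldol addition of the dilithium enediolate of propanoic acid (22, LiN(i-Pr)2) gives the β-hydroxy acid F3. Copper-catalysed intramolecular O-vinylation of the carboxylic acid (CuI, trans-N,N′-dimethylcyclohexane-1,2-diamine, K2CO3, dioxane, 65 °C), which proceeds with retention of alkene geometry, closes the hydroxy enol lactone F4. Dess–Martin oxidation gives the free tetronic acid F5, and Me2SO4 with K2CO3 in acetone returns to 25.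

Step 14. The process at risk is fragmentation of the propanoate enolate into methylketene and the α-keto ester enolate before ring closure, or methylation at the lactone carbonyl oxygen instead of the C4 oxygen. The fallback sets out from 19 and comes back at 25; it uses a preformed tetronate. Addition of 5-lithio-4-methoxy-3-methylfuran-2(5H)-one (from the known furanone and LiN(i-Pr)2, THF, −78 °C) to 19 gives the aldol adduct F6. Mesylation gives the methanesulfonate F7, and elimination with DBU gives mainly the (5Z)-ylidene tetronate F8, the geometric isomer of 25. Sensitised photoisomerisation (350 nm, benzene, catalytic diphenyl disulfide) should give a Z/E mixture from which 25 is separated by chromatography, with the (5Z) isomer recycled.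

Step 17. The process at risk is ruthenium-hydride-mediated migration of the skipped diene into conjugation, intermolecular metathesis at the vinyl acetal outrunning ring closure, or premature ionisation of the acetal. The fallback sets out from Grignard solution 2 and 15 and comes back at 30; it carries a preformed furan through the known chemistry of steps 6 and 9–14. Grignard reagent 2 and 3-(bromomethyl)furan (Li2CuCl4, THF) give trimethyl[5-(furan-3-yl)pent-1-yn-1-yl]silane F9, and K2CO3 in MeOH gives 3-(pent-4-yn-1-yl)furan F10. Carboalumination (Me3Al, Cp2ZrCl2) gives the alkenylalane [(1E)-5-(furan-3-yl)-2-methylpent-1-en-1-yl]dimethylalane F11, which is coupled with 15 under Pd(PPh3)4 to give the silyl ether F12. Acid methanolysis gives the alcohol F13 and Dess–Martin oxidation the aldehyde F14. Olefination with 20 gives the bromoacrylate F15, copper-catalysed coupling with 22 gives the enol propanoate F16, and Dieckmann condensation gives the lithium tetronate F17, which is methylated with Me2SO4 to 30.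

Further compounds
F1 | step 13 | (2E,4S,8E,11E)-2-bromo-17-{[tert-butyl(diphenyl)silyl]oxy}-4,8,12-trimethyl-16-methylideneheptadeca-2,8,11-trien-1-ol | OC/C(Br)=C\[C@@H](C)CCC/C(C)=C/C/C=C(\C)CCCC(=C)CO[Si](c1ccccc1)(c1ccccc1)C(C)(C)C
F2 | step 13 | (2E,4S,8E,11E)-2-bromo-17-{[tert-butyl(diphenyl)silyl]oxy}-4,8,12-trimethyl-16-methylideneheptadeca-2,8,11-trienal | O=C/C(Br)=C\[C@@H](C)CCC/C(C)=C/C/C=C(\C)CCCC(=C)CO[Si](c1ccccc1)(c1ccccc1)C(C)(C)C
F3 | step 13 | (4E,6S,10E,13E)-4-bromo-19-{[tert-butyl(diphenyl)silyl]oxy}-3-hydroxy-2,6,10,14-tetramethyl-18-methylidenenonadeca-4,10,13-trienoic acid (diastereomers at C2 and C3) | OC(=O)C(C)C(O)/C(Br)=C\[C@@H](C)CCC/C(C)=C/C/C=C(\C)CCCC(=C)CO[Si](c1ccccc1)(c1ccccc1)C(C)(C)C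
F4 | step 13 | (5E)-5-[(2S,6E,9E)-15-{[tert-butyl(diphenyl)silyl]oxy}-2,6,10-trimethyl-14-methylidenepentadeca-6,9-dien-1-ylidene]-4-hydroxy-3-methyloxolan-2-one (diastereomers at C3 and C4) | CC1C(O)/C(=C\[C@@H](C)CCC/C(C)=C/C/C=C(\C)CCCC(=C)CO[Si](c2ccccc2)(c2ccccc2)C(C)(C)C)OC1=O
F5 | step 13 | (5E)-5-[(2S,6E,9E)-15-{[tert-butyl(diphenyl)silyl]oxy}-2,6,10-trimethyl-14-methylidenepentadeca-6,9-dien-1-ylidene]-4-hydroxy-3-methylfuran-2(5H)-one | CC1=C(O)/C(=C\[C@@H](C)CCC/C(C)=C/C/C=C(\C)CCCC(=C)CO[Si](c2ccccc2)(c2ccccc2)C(C)(C)C)OC1=O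
F6 | step 14 | 5-[(2S,6E,9E)-15-{[tert-butyl(diphenyl)silyl]oxy}-1-hydroxy-2,6,10-trimethyl-14-methylidenepentadeca-6,9-dien-1-yl]-4-methoxy-3-methylfuran-2(5H)-one (diastereomers at C5 and the carbinol carbon) | CC1=C(OC)C(C(O)[C@@H](C)CCC/C(C)=C/C/C=C(\C)CCCC(=C)CO[Si](c2ccccc2)(c2ccccc2)C(C)(C)C)OC1=O
F7 | step 14 | methanesulfonate of F6 | CC1=C(OC)C(C(OS(C)(=O)=O)[C@@H](C)CCC/C(C)=C/C/C=C(\C)CCCC(=C)CO[Si](c2ccccc2)(c2ccccc2)C(C)(C)C)OC1=O
F8 | step 14 | (5Z)-5-[(2S,6E,9E)-15-{[tert-butyl(diphenyl)silyl]oxy}-2,6,10-trimethyl-14-methylidenepentadeca-6,9-dien-1-ylidene]-4-methoxy-3-methylfuran-2(5H)-one | CC1=C(OC)/C(=C/[C@@H](C)CCC/C(C)=C/C/C=C(\C)CCCC(=C)CO[Si](c2ccccc2)(c2ccccc2)C(C)(C)C)OC1=O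
F9 | step 17 | trimethyl[5-(furan-3-yl)pent-1-yn-1-yl]silane | C[Si](C)(C)C#CCCCc1ccoc1
F10 | step 17 | 3-(pent-4-yn-1-yl)furan | C#CCCCc1ccoc1
F11 | step 17 | [(1E)-5-(furan-3-yl)-2-methylpent-1-en-1-yl]dimethylalane | C[Al](C)/C=C(\C)CCCc1ccoc1
F12 | step 17 | tert-butyl{[(2S,6E,9E)-13-(furan-3-yl)-2,6,10-trimethyltrideca-6,9-dien-1-yl]oxy}dimethylsilane | CC(C)(C)[Si](C)(C)OC[C@@H](C)CCC/C(C)=C/C/C=C(\C)CCCc1ccoc1
F13 | step 17 | (2S,6E,9E)-13-(furan-3-yl)-2,6,10-trimethyltrideca-6,9-dien-1-ol | OC[C@@H](C)CCC/C(C)=C/C/C=C(\C)CCCc1ccoc1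
F14 | step 17 | (2S,6E,9E)-13-(furan-3-yl)-2,6,10-trimethyltrideca-6,9-dienal | O=C[C@@H](C)CCC/C(C)=C/C/C=C(\C)CCCc1ccoc1
F15 | step 17 | methyl (2E,4S,8E,11E)-2-bromo-15-(furan-3-yl)-4,8,12-trimethylpentadeca-2,8,11-trienoate | COC(=O)/C(Br)=C\[C@@H](C)CCC/C(C)=C/C/C=C(\C)CCCc1ccoc1
F16 | step 17 | methyl (2E,4S,8E,11E)-15-(furan-3-yl)-4,8,12-trimethyl-2-(propanoyloxy)pentadeca-2,8,11-trienoate | COC(=O)/C(OC(=O)CC)=C\[C@@H](C)CCC/C(C)=C/C/C=C(\C)CCCc1ccoc1
F17 | step 17 | lithium 4-olate (lithium tetronate) of (5E)-5-[(2S,6E,9E)-13-(furan-3-yl)-2,6,10-trimethyltrideca-6,9-dien-1-ylidene]-4-hydroxy-3-methylfuran-2(5H)-one | [Li+].CC1=C([O-])/C(=C\[C@@H](C)CCC/C(C)=C/C/C=C(\C)CCCc2ccoc2)OC1=O
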